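The leftover was what I reckoned on: the D charged beyond Q, the limiting reagent, is what remains to spread over the other forms.

- cedar: D 0.31 M; Q 0.0620 M; time 1.0 min
- larch: D 0.31 M; Q 0.0620 M; time 2.0 min

1. which of these there is most of at the end, counted by the D in it, cedar (L / J / D / E)
2. which of these there is most of at the end, counted by the D in it, larch (L / J / D / E)
3. amount of the one of these that there is most of at the end, in percent of the D charged, cedar
4. amount of the one of these that there is most of at the end, in percent of the D charged, larch

- percentages count the D that a species holds: one D.J counts as two
- J is meant together with its D.J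
- in an amount of J, one D.J counts as one J
- run time (cedar): 1.0 min

    D ⇌ J (K1 = 1.5, k1 = 0.0140 /s)
    D ⇌ L (K2 = 2.8, k2 = 3.65 × 10⁻⁴ /s)
    D ⇌ E (K3 = 11.9, k3 = 0.0132 /s)
    D + J ⇌ D.J, settled at all times (K4 = 1.60 /M)
    D + Q → D.Q (k5 = 4.09 /M/s)

Who takes D first? With Q held at its charge, step 5 gives D a half-life of 2.7 s, far shorter than the 0.88 min of the forward step to E. So I booked Q as bound at the outset, which left 0.248 M of D, or 80.0 % of the charge, in both cedar and larch.

Which route takes that leftover? The forward constants of E and J stand at a ratio of 0.943, so they start nearly level, while the step to L has hardly any of the pace of the step to E, and I set L aside. The equilibrium constants part them by a factor of 7.93. I therefore carried E's ceiling, the share of the charged D that E holds once the leftover has balanced among D, J and E, with L and D.J set aside: the leftover times K3/(1 + K1 + K3), or 66.1 %. The same sum gives J 8.33 %.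

How soon does that difference show? The relaxation half-life of D and free J, reckoned for larch, is 0.495 min, shorter than the 1.0 min of cedar, so I expected J to level off while E climbed on. I committed to E as the largest in both flasks, below its ceiling; my reckoning gave no closer percentage.

The forecast gave E at 30 % for cedar and E at 40 % for larch, on the ground that “E keeps growing”.

Cedar gave E 30.7 %, J 25.4 % and D 20.6 %; larch gave E 40.4 %, J 24.9 % and D 12.1 %.

Larch had not come to rest at 2.0 min: E stood at 61.1 % of its ceiling. The neighbour flask with 0.015 M of Q has a ceiling of 78.6 % and read 47.7 % of E at that time, 60.7 % of it. Left ten times as long, larch held 62.9 % of E at 20.0 min, and cedar 60.9 % at 10.0 min. In larch, J with its D.J fell from 24.9 % to 8.20 %, close to its 8.33 %. L was still low, 3.42 % at 20.0 min against the 13.0 % that its constant gives once it joins the balance.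

The constants stand for no real mixture; the flask was simulated.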